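**Strategy.** The ten-membered carbocycle (C1–C10, germacrane numbering) is closed last, at C3–C4, by an intramolecular Nozaki–Hiyama–Kishi reaction. The step exploits the (Z)-C4=C5 alkene and its neighbouring C3 carbinol, the retron of an alkenylchromium–aldehyde addition: in one operation it forms the ring, the C3–C4 bond and the C3 stereocentre and releases the unprotected target. The precursor is a seco-germacranolide aldehyde that already carries the trans α-methylene-γ-lactone ring (O–C6–C7–C11–C12), the cis C1–O–C10 oxirane, the C8 isobutyrate and a (Z)-2-iodopropenyl group on C6; cis-alkene, lactone and oxirane fold the chain for closure.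

Key step: step 15

Remark: germacrane numbering is used for all seco intermediates (ring carbons C1–C10, lactone carbons C11–C13, C14 on C10, C15 on C4). The target SMILES defines a 4Z alkene and a cis-1,10-oxirane, i.e. (1R,3S,6S,7S,8R,10S); the route is planned for exactly this isomer.
Remark: in every intermediate that carries the iodoalkene the CIP descriptor at C6 reads R (iodine raises the priority of C5); the spatial arrangement is that of 6S in the target.

Step 1
Reactants: 1 dimethyl itaconate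
Product: 2 3-(methoxycarbonyl)but-3-enoic acid
Conditions: LiOH·H2O (1.0 equiv), THF/H2O, 0 °C; then 1 M HCl
Reagents that add atoms: lithium hydroxide, [Li+].[OH-]
Why: Regioselective saponification, in which hydroxide attacks the non-conjugated (acetate-type) ester faster than the cross-conjugated acrylate ester, so one equivalent at 0 °C should stop at the half-ester without moving the exocyclic alkene.

Step 2
Reactants: 2 3-(methoxycarbonyl)but-3-enoic acid; 3 (4R)-4-benzyl-1,3-thiazolidine-2-thione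
Product: 4 methyl 2-{2-[(4R)-4-benzyl-2-sulfanylidene-1,3-thiazolidin-3-yl]-2-oxoethyl}prop-2-enoate
Conditions: EDC·HCl, DMAP (cat.), CH2Cl2, 0 °C to rt
Reagents that add atoms: none
Why: Carbodiimide (Steglich-type) N-acylation is the standard entry to Crimmins N-acyl thiazolidinethiones and is mild enough to keep the 1,1-disubstituted alkene out of conjugation.

Step 3
Reactants: 5 but-2-yn-1-ol
Product: 6 (2Z)-3-iodobut-2-en-1-ol
Conditions: NaAlH2(OCH2CH2OMe)2 (Red-Al), THF, 0 °C to rt; then I2, THF, −78 °C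
Reagents that add atoms: iodine, II
Why: Hydroxyl-directed trans-hydroalumination of the propargylic alcohol places aluminium on C3 anti to the new hydrogen, and iodinolysis with retention should give the (Z)-iodoalkene.

Step 4
Reactants: 6 (2Z)-3-iodobut-2-en-1-ol
Product: 7 (2Z)-3-iodobut-2-enal
Conditions: MnO2 (activated, excess), CH2Cl2, rt, dark; used directly
Reagents that add atoms: none
Why: Neutral allylic oxidation with MnO2 should give the β-iodo enal without Z/E isomerisation.

Step 5
Reactants: 4 methyl 2-{2-[(4R)-4-benzyl-2-sulfanylidene-1,3-thiazolidin-3-yl]-2-oxoethyl}prop-2-enoate; 7 (2Z)-3-iodobut-2-enal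
Product: 8 methyl 2-{(2R,3R,4Z)-1-[(4R)-4-benzyl-2-sulfanylidene-1,3-thiazolidin-3-yl]-3-hydroxy-5-iodo-1-oxohex-4-en-2-yl}prop-2-enoate
Conditions: TiCl4 (1.05 equiv), i-Pr2NEt (1.1 equiv), N-methylpyrrolidinone (1.0 equiv), CH2Cl2, 0 °C; then 7, −78 °C; cold aq. NH4Cl
Reagents that add atoms: none
Why: Crimmins titanium-enolate aldol addition in its "Evans-syn" mode (Z-enolate, non-chelated Zimmerman–Traxler chair, aldehyde on the face away from the benzyl group of the (R)-auxiliary) sets C6 and C7 as the syn pair that later becomes the trans-lactone, and the cold quench should leave the γ-hydroxy methyl ester unlactonised.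

Step 6
Reactants: 8 methyl 2-{(2R,3R,4Z)-1-[(4R)-4-benzyl-2-sulfanylidene-1,3-thiazolidin-3-yl]-3-hydroxy-5-iodo-1-oxohex-4-en-2-yl}prop-2-enoate
Product: 9 methyl 2-{(2R,3R,4Z)-1-[(4R)-4-benzyl-2-sulfanylidene-1,3-thiazolidin-3-yl]-5-iodo-1-oxo-3-(triethylsilyloxy)hex-4-en-2-yl}prop-2-enoate
Conditions: Et3SiOTf, 2,6-lutidine, CH2Cl2, −78 °C
Reagents that add atoms: triethylsilyl trifluoromethanesulfonate, CC[Si](CC)(CC)OS(=O)(=O)C(F)(F)F
Why: Silylation of the secondary allylic alcohol (silyl triflate with a hindered pyridine base) blocks retro-aldol cleavage and premature lactonisation.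

Step 7
Reactants: 9 methyl 2-{(2R,3R,4Z)-1-[(4R)-4-benzyl-2-sulfanylidene-1,3-thiazolidin-3-yl]-5-iodo-1-oxo-3-(triethylsilyloxy)hex-4-en-2-yl}prop-2-enoate
Product: 10 methyl 2-[(2R,3R,4Z)-5-iodo-1-oxo-3-(triethylsilyloxy)hex-4-en-2-yl]prop-2-enoate
Conditions: i-Bu2AlH (1.2 equiv), CH2Cl2, −78 °C; aq. KNaC4H4O6 (potassium sodium tartrate); used crude
Reagents that add atoms: none
Why: Reductive cleavage of the highly activated N-acyl thiazolidinethione by i-Bu2AlH gives the aldehyde directly through a chelated tetrahedral intermediate at −78 °C, where the methyl acrylate ester should be untouched, and the neutral work-up avoids epimerisation at C7.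

Step 8
Reactants: 11 3-(tert-butyldimethylsilyloxy)propan-1-ol
Product: 12 3-(tert-butyldimethylsilyloxy)propyl N,N-diisopropylcarbamate
Conditions: i-Pr2NCOCl, Et3N, CH2Cl2, reflux
Reagents that add atoms: N,N-diisopropylcarbamoyl chloride, CC(C)N(C(C)C)C(Cl)=O
Why: O-Carbamoylation gives the Hoppe carbamate required for sparteine-mediated α-lithiation.

Step 9
Reactants: 12 3-(tert-butyldimethylsilyloxy)propyl N,N-diisopropylcarbamate; 13 4,4,5,5-tetramethyl-2-(prop-1-en-2-yl)-1,3,2-dioxaborolane
Product: 15 tert-butyl(dimethyl){[(3R)-4-methyl-3-(4,4,5,5-tetramethyl-1,3,2-dioxaborolan-2-yl)pent-4-en-1-yl]oxy}silane, via lithium boronate complex 14 (not isolated)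
Conditions: s-BuLi, (−)-sparteine, Et2O, −78 °C; then 13, −78 °C; then MgBr2·OEt2, −78 °C to reflux
Reagents that add atoms: none
Why: Hoppe–Aggarwal lithiation–borylation, in which s-BuLi/(−)-sparteine removes the pro-S proton, the (S)-lithiated carbamate captures the alkenylboronate with retention, and 1,2-migration of the isopropenyl group with inversion should deliver the (R)-configured α-substituted allylboronate.

Step 10
Reactants: 10 methyl 2-[(2R,3R,4Z)-5-iodo-1-oxo-3-(triethylsilyloxy)hex-4-en-2-yl]prop-2-enoate; 15 tert-butyl(dimethyl){[(3R)-4-methyl-3-(4,4,5,5-tetramethyl-1,3,2-dioxaborolan-2-yl)pent-4-en-1-yl]oxy}silane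
Product: 17 methyl 2-[(2Z,4R,5S,6R,8Z)-11-(tert-butyldimethylsilyloxy)-6-hydroxy-2-iodo-8-methyl-4-(triethylsilyloxy)undeca-2,8-dien-5-yl]prop-2-enoate, via O-boryl ether 16 (not isolated)
Conditions: 15 (1.5 equiv), CH2Cl2 (1 M), 4 Å MS, rt; then aq. NaHCO3
Reagents that add atoms: none
Why: Hoffmann-type allylboration with an α-chiral allylboronate through a closed chair transition state, in which the CH2CH2OSi group sits axial (away from the pinacol oxygens and free of A(1,2) strain with the 2-methyl group), should give the (Z)-C10=C1 alkene and transfer the boron-bearing stereocentre to C8 (8R), reagent control being reinforced by Felkin–Anh approach anti to C6.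

Step 11
Reactants: 17 methyl 2-[(2Z,4R,5S,6R,8Z)-11-(tert-butyldimethylsilyloxy)-6-hydroxy-2-iodo-8-methyl-4-(triethylsilyloxy)undeca-2,8-dien-5-yl]prop-2-enoate
Product: 18 methyl 2-[(2Z,4R,5S,6R,8Z)-11-(tert-butyldimethylsilyloxy)-2-iodo-8-methyl-6-(2-methylpropanoyloxy)-4-(triethylsilyloxy)undeca-2,8-dien-5-yl]prop-2-enoate
Conditions: (i-PrCO)2O, DMAP (cat.), pyridine, CH2Cl2, 0 °C to rt
Reagents that add atoms: isobutyric anhydride, CC(C)C(=O)OC(=O)C(C)C
Why: DMAP-catalysed acyl transfer installs the C8 isobutyrate while every other hydroxyl is still silylated, so no stereocentre or competing hydroxyl is touched.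

Step 12
Reactants: 18 methyl 2-[(2Z,4R,5S,6R,8Z)-11-(tert-butyldimethylsilyloxy)-2-iodo-8-methyl-6-(2-methylpropanoyloxy)-4-(triethylsilyloxy)undeca-2,8-dien-5-yl]prop-2-enoate
Product: 20 (1R,3Z)-6-hydroxy-1-{(2R,3S)-2-[(1Z)-2-iodoprop-1-en-1-yl]-4-methylidene-5-oxooxolan-3-yl}-3-methylhex-3-en-1-yl 2-methylpropanoate, via dihydroxy methyl ester 19 (not isolated)
Conditions: HF·pyridine, pyridine, THF, 0 °C to rt; then PPTS (cat.), PhMe, 50 °C
Reagents that add atoms: none
Why: Fluoride-mediated removal of both silyl ethers followed by acid-catalysed 5-exo-trig lactonisation of the C6 hydroxyl onto the acrylate ester should close the trans α-methylene-γ-butyrolactone (C6/C7 from step 5), only the 12,6-lactone being possible because O-8 is acylated.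

Step 13
Reactants: 20 (1R,3Z)-6-hydroxy-1-{(2R,3S)-2-[(1Z)-2-iodoprop-1-en-1-yl]-4-methylidene-5-oxooxolan-3-yl}-3-methylhex-3-en-1-yl 2-methylpropanoate
Product: 21 (1R)-2-[(2S,3R)-3-(2-hydroxyethyl)-2-methyloxiran-2-yl]-1-{(2R,3S)-2-[(1Z)-2-iodoprop-1-en-1-yl]-4-methylidene-5-oxooxolan-3-yl}ethyl 2-methylpropanoate
Conditions: D-fructose-derived Shi ketone (0.3 equiv), KHSO5 (as Oxone), K2CO3, Bu4NHSO4, MeCN/CH2(OMe)2, aq. Na2B4O7 buffer (pH 10.5), 0 °C
Reagents that add atoms: potassium peroxymonosulfate, [K+].[O-]S(=O)(=O)OO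
Why: Shi asymmetric epoxidation, in which the chiral dioxirane attacks only the electron-rich trisubstituted C1=C10 alkene (iodoalkene and acrylate are deactivated) through the spiro transition state with the olefinic hydrogen in the hindered quadrant, should deliver oxygen to the face that gives the (1R,10S) cis-oxirane under reagent control.

Step 14
Reactants: 21 (1R)-2-[(2S,3R)-3-(2-hydroxyethyl)-2-methyloxiran-2-yl]-1-{(2R,3S)-2-[(1Z)-2-iodoprop-1-en-1-yl]-4-methylidene-5-oxooxolan-3-yl}ethyl 2-methylpropanoate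
Product: 22 (1R)-1-{(2R,3S)-2-[(1Z)-2-iodoprop-1-en-1-yl]-4-methylidene-5-oxooxolan-3-yl}-2-[(2S,3R)-2-methyl-3-(2-oxoethyl)oxiran-2-yl]ethyl 2-methylpropanoate
Conditions: Dess–Martin periodinane, NaHCO3, CH2Cl2, 0 °C; filtered and used at once
Reagents that add atoms: none
Why: Buffered Dess–Martin oxidation converts the primary alcohol into the β,γ-epoxy aldehyde without acid or base strong enough to open the oxirane by β-elimination.

Step 15
Reactants: 22 (1R)-1-{(2R,3S)-2-[(1Z)-2-iodoprop-1-en-1-yl]-4-methylidene-5-oxooxolan-3-yl}-2-[(2S,3R)-2-methyl-3-(2-oxoethyl)oxiran-2-yl]ethyl 2-methylpropanoate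
Product: 23 (1R,3S,4Z,6S,7S,8R,10S)-1,10-epoxy-3-hydroxy-8-(2-methylpropanoyloxy)germacra-4,11(13)-dien-12,6-olide
Conditions: CrCl2 (15 equiv), NiCl2 (0.3 equiv), degassed DMSO/THF, rt, 22 added by syringe pump over 12 h (final 2 mM); aq. NH4Cl
Reagents that add atoms: none
Why: NiCl2 is reduced by CrCl2 to zerovalent nickel, which inserts into the C4–I bond with retention of the Z geometry, and transmetalation gives an alkenyl species of trivalent chromium that adds to the C3 aldehyde; this is the Nozaki–Hiyama–Kishi reaction in its macrocyclising form. The C1–C10 carbocycle is closed by a 10-exo-trig 1,2-addition that forms the C3–C4 bond. C3 is set under conformational control by the cis-alkene: allylic 1,3-strain should keep the aldehyde hydrogen in the alkene plane facing H-6, the tether must leave C3 on the face on which C7 leaves C6, and the chromium-bound oxygen is then delivered on the open outer face, syn to the lactone oxygen on C6, which corresponds to 3S. The step needs chemoselectivity, which the reagent supplies because alkenylchromium adds to aldehydes but not to the lactone, the isobutyrate, the oxirane or the acrylate. It also needs cyclisation to outrun oligomerisation, which high dilution and the three folding elements (cis-alkene, trans-lactone, cis-oxirane) should secure, and the near-neutral medium should spare the β,γ-epoxy aldehyde.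

**Compound list**

1 | dimethyl itaconate (dimethyl 2-methylidenebutanedioate) | COC(=O)CC(=C)C(=O)OC | starting material
2 | 3-(methoxycarbonyl)but-3-enoic acid | OC(=O)CC(=C)C(=O)OC | intermediate
3 | (4R)-4-benzyl-1,3-thiazolidine-2-thione | S=C1SC[C@@H](Cc2ccccc2)N1 | starting material
4 | methyl 2-{2-[(4R)-4-benzyl-2-sulfanylidene-1,3-thiazolidin-3-yl]-2-oxoethyl}prop-2-enoate | COC(=O)C(=C)CC(=O)N1[C@H](Cc2ccccc2)CSC1=S | intermediate
5 | but-2-yn-1-ol | CC#CCO | starting material
6 | (2Z)-3-iodobut-2-en-1-ol | OC/C=C(/C)I | intermediate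
7 | (2Z)-3-iodobut-2-enal | O=C/C=C(/C)I | intermediate
8 | methyl 2-{(2R,3R,4Z)-1-[(4R)-4-benzyl-2-sulfanylidene-1,3-thiazolidin-3-yl]-3-hydroxy-5-iodo-1-oxohex-4-en-2-yl}prop-2-enoate | COC(=O)C(=C)[C@H]([C@@H](O)/C=C(/C)I)C(=O)N1[C@H](Cc2ccccc2)CSC1=S | intermediate
9 | methyl 2-{(2R,3R,4Z)-1-[(4R)-4-benzyl-2-sulfanylidene-1,3-thiazolidin-3-yl]-5-iodo-1-oxo-3-(triethylsilyloxy)hex-4-en-2-yl}prop-2-enoate | COC(=O)C(=C)[C@H]([C@@H](O[Si](CC)(CC)CC)/C=C(/C)I)C(=O)N1[C@H](Cc2ccccc2)CSC1=S | intermediate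
10 | methyl 2-[(2R,3R,4Z)-5-iodo-1-oxo-3-(triethylsilyloxy)hex-4-en-2-yl]prop-2-enoate | COC(=O)C(=C)[C@H]([C@@H](O[Si](CC)(CC)CC)/C=C(/C)I)C=O | intermediate
11 | 3-(tert-butyldimethylsilyloxy)propan-1-ol | OCCCO[Si](C)(C)C(C)(C)C | starting material
12 | 3-(tert-butyldimethylsilyloxy)propyl N,N-diisopropylcarbamate | CC(C)N(C(C)C)C(=O)OCCCO[Si](C)(C)C(C)(C)C | intermediate
13 | 4,4,5,5-tetramethyl-2-(prop-1-en-2-yl)-1,3,2-dioxaborolane (isopropenylboronic acid pinacol ester) | CC(=C)B1OC(C)(C)C(C)(C)O1 | starting material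
14 | lithium [(1S)-3-(tert-butyldimethylsilyloxy)-1-(diisopropylcarbamoyloxy)propyl](prop-1-en-2-yl)(pinacolato)borate | [Li+].CC(=C)[B-]1(OC(C)(C)C(C)(C)O1)[C@@H](CCO[Si](C)(C)C(C)(C)C)OC(=O)N(C(C)C)C(C)C | intermediate (not isolated)
15 | tert-butyl(dimethyl){[(3R)-4-methyl-3-(4,4,5,5-tetramethyl-1,3,2-dioxaborolan-2-yl)pent-4-en-1-yl]oxy}silane | CC(=C)[C@@H](CCO[Si](C)(C)C(C)(C)C)B1OC(C)(C)C(C)(C)O1 | intermediate
16 | methyl 2-[(2Z,4R,5S,6R,8Z)-11-(tert-butyldimethylsilyloxy)-2-iodo-8-methyl-6-[(4,4,5,5-tetramethyl-1,3,2-dioxaborolan-2-yl)oxy]-4-(triethylsilyloxy)undeca-2,8-dien-5-yl]prop-2-enoate | COC(=O)C(=C)[C@H]([C@@H](O[Si](CC)(CC)CC)/C=C(/C)I)[C@H](OB1OC(C)(C)C(C)(C)O1)C/C(C)=C\CCO[Si](C)(C)C(C)(C)C | intermediate (not isolated)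
17 | methyl 2-[(2Z,4R,5S,6R,8Z)-11-(tert-butyldimethylsilyloxy)-6-hydroxy-2-iodo-8-methyl-4-(triethylsilyloxy)undeca-2,8-dien-5-yl]prop-2-enoate | COC(=O)C(=C)[C@H]([C@@H](O[Si](CC)(CC)CC)/C=C(/C)I)[C@H](O)C/C(C)=C\CCO[Si](C)(C)C(C)(C)C | intermediate
18 | methyl 2-[(2Z,4R,5S,6R,8Z)-11-(tert-butyldimethylsilyloxy)-2-iodo-8-methyl-6-(2-methylpropanoyloxy)-4-(triethylsilyloxy)undeca-2,8-dien-5-yl]prop-2-enoate | COC(=O)C(=C)[C@H]([C@@H](O[Si](CC)(CC)CC)/C=C(/C)I)[C@H](OC(=O)C(C)C)C/C(C)=C\CCO[Si](C)(C)C(C)(C)C | intermediate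
19 | methyl 2-[(2Z,4R,5R,6R,8Z)-4,11-dihydroxy-2-iodo-8-methyl-6-(2-methylpropanoyloxy)undeca-2,8-dien-5-yl]prop-2-enoate | COC(=O)C(=C)[C@H]([C@@H](O)/C=C(/C)I)[C@H](OC(=O)C(C)C)C/C(C)=C\CCO | intermediate (not isolated)
20 | (1R,3Z)-6-hydroxy-1-{(2R,3S)-2-[(1Z)-2-iodoprop-1-en-1-yl]-4-methylidene-5-oxooxolan-3-yl}-3-methylhex-3-en-1-yl 2-methylpropanoate | C=C1C(=O)O[C@@H](/C=C(/C)I)[C@@H]1[C@H](OC(=O)C(C)C)C/C(C)=C\CCO | intermediate
21 | (1R)-2-[(2S,3R)-3-(2-hydroxyethyl)-2-methyloxiran-2-yl]-1-{(2R,3S)-2-[(1Z)-2-iodoprop-1-en-1-yl]-4-methylidene-5-oxooxolan-3-yl}ethyl 2-methylpropanoate | C=C1C(=O)O[C@@H](/C=C(/C)I)[C@@H]1[C@H](OC(=O)C(C)C)C[C@]2(C)O[C@@H]2CCO | intermediate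
22 | (1R)-1-{(2R,3S)-2-[(1Z)-2-iodoprop-1-en-1-yl]-4-methylidene-5-oxooxolan-3-yl}-2-[(2S,3R)-2-methyl-3-(2-oxoethyl)oxiran-2-yl]ethyl 2-methylpropanoate | C=C1C(=O)O[C@@H](/C=C(/C)I)[C@@H]1[C@H](OC(=O)C(C)C)C[C@]2(C)O[C@@H]2CC=O | intermediate
23 | (1R,3S,4Z,6S,7S,8R,10S)-1,10-epoxy-3-hydroxy-8-(2-methylpropanoyloxy)germacra-4,11(13)-dien-12,6-olide | C=C1C(=O)O[C@H]2/C=C(/C)[C@@H](O)C[C@H]3O[C@@]3(C)C[C@@H](OC(=O)C(C)C)[C@H]12 | target

**Step count.** Total: 15 steps. Longest linear sequence: 11 steps (1, 2, 5, 6, 7, 10, 11, 12, 13, 14, 15).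

**Steps most likely to fail, with fallbacks**

Step 15. The risk is poor facial selectivity in the alkenylchromium addition, i.e. delivery of the C3 oxygen on the inner face, or erosion to an epimer mixture. The fallback sets out from 22 and returns at 23; it keeps the ring closure but separates it from the C3 configuration. The cyclisation is run as in step 15, and the product, now the (3R)-epimer of 23 F1 (alone or in a mixture), is oxidised with MnO2 in CH2Cl2 to the cross-conjugated 3-oxo compound F2. Reduction of F2 with catecholborane and (R)-2-methyl-CBS-oxazaborolidine in toluene at −78 °C, the alkenyl group acting as the large substituent, should then give the 3S alcohol 23 under reagent control.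

Step 10. The risks are loss of Z/E control if the α-substituent takes the equatorial position, and slow addition to the hindered aldehyde, which would give 10 time to isomerise into conjugation. The fallback sets out from 10 and 11 and returns at 17; it replaces the boronate by an allylbarium reagent that adds through its α-carbon with retention of alkene geometry. Alcohol 11 is oxidised with Dess–Martin periodinane to 3-(tert-butyldimethylsilyloxy)propanal F3. Still–Gennari olefination with methyl 2-[bis(2,2,2-trifluoroethoxy)phosphoryl]propanoate (KN(SiMe3)2, 18-crown-6, THF, −78 °C) should give the (Z)-enoate F4. Reduction with i-Bu2AlH gives the (Z)-allylic alcohol F5, and MsCl/Et3N followed by LiCl gives the (Z)-allylic chloride F6. F6 is converted with activated barium (BaI2, lithium biphenylide LiC12H10, THF, −78 °C) into the allylbarium chloride, which is added to aldehyde 10 at −78 °C and should give 17 directly. The C8 configuration then rests on Felkin–Anh approach anti to C6.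

Step 13. The risks are poor facial selectivity of the dioxirane on the (Z)-trisubstituted (neryl-type) alkene, and hydrolysis or conjugate addition at the α-methylene lactone in the pH 10.5 medium. The fallback sets out from 20 and returns at 21; it replaces the external dioxirane in aqueous base by hydroxyl-directed, ligand-controlled oxygen transfer in a neutral organic medium. The free C3 hydroxyl makes 20 a homoallylic alcohol, the substrate class of the Yamamoto asymmetric epoxidation (VO(Oi-Pr)3, a C2-symmetric bis-hydroxamic acid ligand derived from trans-cyclohexane-1,2-diamine, cumene hydroperoxide, toluene, rt). The ligand antipode matched to the (1R,10S) oxirane would be used; no new compound arises (F0).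

**Further compounds**

F1 | step 15 | (1R,3R,4Z,6S,7S,8R,10S)-1,10-epoxy-3-hydroxy-8-(2-methylpropanoyloxy)germacra-4,11(13)-dien-12,6-olide (3-epimer of 23) | C=C1C(=O)O[C@H]2/C=C(/C)[C@H](O)C[C@H]3O[C@@]3(C)C[C@@H](OC(=O)C(C)C)[C@H]12
F2 | step 15 | (1R,4Z,6S,7S,8R,10S)-1,10-epoxy-8-(2-methylpropanoyloxy)-3-oxogermacra-4,11(13)-dien-12,6-olide | C=C1C(=O)O[C@H]2/C=C(/C)C(=O)C[C@H]3O[C@@]3(C)C[C@@H](OC(=O)C(C)C)[C@H]12
F3 | step 10 | 3-(tert-butyldimethylsilyloxy)propanal | O=CCCO[Si](C)(C)C(C)(C)C
F4 | step 10 | methyl (2Z)-5-(tert-butyldimethylsilyloxy)-2-methylpent-2-enoate | COC(=O)/C(C)=C\CCO[Si](C)(C)C(C)(C)C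
F5 | step 10 | (2Z)-5-(tert-butyldimethylsilyloxy)-2-methylpent-2-en-1-ol | OC/C(C)=C\CCO[Si](C)(C)C(C)(C)C
F6 | step 10 | tert-butyl{[(3Z)-5-chloro-4-methylpent-3-en-1-yl]oxy}dimethylsilane | ClC/C(C)=C\CCO[Si](C)(C)C(C)(C)C
F0 | step 13 | none | none
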